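**Plan**

1. Numbering: the bicycle is 5H-furo[3,2-b]pyran-5-one (ring A = tetrahydrofuran O1–C2–C3–C3a–C7a; ring B = lactone O4–C5(=O)–C6=C7–C7a–C3a), the side chain is C1′–C5′. Retrosynthetic cuts, in order: the C3′ carbinol back to a ketone and C1′=C2′ (Wittig) to a C2 aldehyde plus a lactate-derived acyl ylide; then O1–C7a; then the ring B alkene (metathesis) and the O4–C5 ester bond; finally C3a–C7a (vinyl addition to a threose aldehyde).
2. Forward order: ring B first, built as its deconjugated isomer (alkene at C7=C7a) by esterification and ring-closing metathesis; ring A second, by an oxidative alkoxylation in which O1 adds to C7a and the alkene returns to C6=C7; side chain last.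
3. Enabling feature: C7a is the γ-carbon of the unsaturated lactone, and O1 (on C2) sits three carbons from it (C2–C3–C3a). In the C7=C7a isomer O1 therefore closes 5-exo onto C7a, and the C6 hydrogens next to the C5 carbonyl supply the hydride that restores conjugation.
4. Stereochemistry: C2 and C3 from L-tartaric acid (2,3-O-isopropylidene-L-threitol); C3a by Felkin–Anh vinyl addition; C7a by the enforced cis fusion of the key step; C4′ from (R)-lactic acid; C3′ by Corey–Bakshi–Shibata reduction; the E alkene from the stabilized ylide.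

Key step: step 7

Remark: the monocyclic lactones carry pyranone numbering (O1, C2=O, C3, C4, C5, C6; side chain C1′–C3′); (R)-lactic acid is assumed to be used as the anhydrous crystalline acid.

**Route**

Step 1
Reactants: 1 (4S,5S)-2,2-dimethyl-1,3-dioxolane-4,5-dimethanol (2,3-O-isopropylidene-L-threitol)
Product: 2 [(4S,5S)-5-({[tert-butyl(diphenyl)silyl]oxy}methyl)-2,2-dimethyl-1,3-dioxolan-4-yl]methanol
Conditions: NaH (1.0 equiv), THF, 0 °C; then TBDPSCl (1.0 equiv), 0 °C → rt
Reagents that add atoms: tert-butyl(chloro)diphenylsilane, CC(C)(C)[Si](Cl)(c1ccccc1)c1ccccc1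
Why: Monodeprotonation of the C2-symmetric diol gives a sparingly soluble monoalkoxide that is silylated once (monoprotection of a symmetric diol); the two hydroxymethyl groups are homotopic, so no regiochemical question arises and no stereocenter is touched.

Step 2
Reactants: 2 [(4S,5S)-5-({[tert-butyl(diphenyl)silyl]oxy}methyl)-2,2-dimethyl-1,3-dioxolan-4-yl]methanol
Product: 3 (4R,5S)-5-({[tert-butyl(diphenyl)silyl]oxy}methyl)-2,2-dimethyl-1,3-dioxolane-4-carbaldehyde
Conditions: Dess–Martin periodinane, CH2Cl2, 0 °C → rt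
Reagents that add atoms: none
Why: Dess–Martin oxidation of the primary alcohol stops at the aldehyde under near-neutral conditions, so the epimerizable α-alkoxy center should be preserved.

Step 3
Reactants: 3 (4R,5S)-5-({[tert-butyl(diphenyl)silyl]oxy}methyl)-2,2-dimethyl-1,3-dioxolane-4-carbaldehyde
Product: 4 (1S)-1-[(4S,5S)-5-({[tert-butyl(diphenyl)silyl]oxy}methyl)-2,2-dimethyl-1,3-dioxolan-4-yl]prop-2-en-1-ol (hydroxyl anti to the neighbouring dioxolane oxygen)
Conditions: CH2=CHMgBr, ZnBr2, THF/Et2O, −78 °C; then H2O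
Reagents that add atoms: vinylmagnesium bromide, C=C[Mg]Br
Why: Carbonyl addition of the vinylzinc reagent formed in the flask should follow the Felkin–Anh model (dioxolane C–O bond anti to the incoming nucleophile) and place the new hydroxyl anti to the adjacent ring oxygen as the major epimer (future C3a), the minor syn epimer being removed by chromatography.

Step 4
Reactants: 4 (1S)-1-[(4S,5S)-5-({[tert-butyl(diphenyl)silyl]oxy}methyl)-2,2-dimethyl-1,3-dioxolan-4-yl]prop-2-en-1-ol
Product: 5 (1S)-1-[(4S,5S)-5-({[tert-butyl(diphenyl)silyl]oxy}methyl)-2,2-dimethyl-1,3-dioxolan-4-yl]prop-2-en-1-yl but-3-enoate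
Conditions: but-3-enoic acid, DCC, DMAP (cat.), CH2Cl2, −10 °C → 0 °C
Reagents that add atoms: but-3-enoic acid, C=CCC(=O)O
Why: Steglich esterification acylates the secondary allylic alcohol with retention at the carbinol carbon, and low temperature with only catalytic DMAP should keep the but-3-enoyl unit from moving into conjugation.

Step 5
Reactants: 5 (1S)-1-[(4S,5S)-5-({[tert-butyl(diphenyl)silyl]oxy}methyl)-2,2-dimethyl-1,3-dioxolan-4-yl]prop-2-en-1-yl but-3-enoate
Product: 6 (6S)-6-[(4S,5S)-5-({[tert-butyl(diphenyl)silyl]oxy}methyl)-2,2-dimethyl-1,3-dioxolan-4-yl]-3,6-dihydro-2H-pyran-2-one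
Conditions: second-generation Grubbs catalyst RuCl2(PCy3)(H2IMes)(=CHPh) (5 mol %), 1,4-benzoquinone (10 mol %), CH2Cl2 (dilute), 40 °C
Reagents that add atoms: none
Why: Ring-closing metathesis of the two terminal alkenes closes the six-membered β,γ-unsaturated lactone (ring B) with loss of ethene, the ring size fixing the Z alkene, and the benzoquinone additive suppresses hydride-mediated migration of the double bond into conjugation.

Step 6
Reactants: 6 (6S)-6-[(4S,5S)-5-({[tert-butyl(diphenyl)silyl]oxy}methyl)-2,2-dimethyl-1,3-dioxolan-4-yl]-3,6-dihydro-2H-pyran-2-one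
Product: 7 (6S)-6-[(1R,2S)-3-{[tert-butyl(diphenyl)silyl]oxy}-1,2-dihydroxypropyl]-3,6-dihydro-2H-pyran-2-one
Conditions: TFA/H2O (9:1), 0 °C
Reagents that add atoms: none
Why: Acid hydrolysis of the isopropylidene acetal frees the two secondary hydroxyls, while the primary TBDPS ether, the lactone and the isolated alkene should tolerate cold aqueous TFA; no stereocenter is involved.

Step 7
Reactants: 7 (6S)-6-[(1R,2S)-3-{[tert-butyl(diphenyl)silyl]oxy}-1,2-dihydroxypropyl]-3,6-dihydro-2H-pyran-2-one
Product: 9 (2S,3R,3aR,7aR)-2-({[tert-butyl(diphenyl)silyl]oxy}methyl)-3-hydroxy-2,3,3a,7a-tetrahydro-5H-furo[3,2-b]pyran-5-one, via C7-chloropalladium adduct 8 (not isolated)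
Conditions: PdCl2(MeCN)2 (10 mol %), 1,4-benzoquinone (2 equiv), THF, rt
Reagents that add atoms: none
Why: PdCl2(MeCN)2 (divalent palladium) binds the ring alkene of 7 (C4=C5 in pyranone numbering, the future C7=C7a) on the face away from the side chain, the C2′ hydroxyl (future O1) adds anti at the future C7a to give the C7–PdCl adduct 8, and syn β-hydride elimination toward the C6 hydrogens α to the lactone carbonyl releases 9 with the alkene back in conjugation, benzoquinone reoxidising the zerovalent palladium formed from HPdCl. The closest known reaction type is the Wacker-type oxidative alkoxylation of cycloalkenes that carry a hydroxyalkyl tether on the allylic carbon, which gives cis-fused bicyclic allylic ethers. Ring A closes in the 5-exo-trig mode. The only new stereocenter, C7a, is controlled by C3a: the three-atom tether C3a–C3–C2–O1 can reach only the alkene face on which it is held, so the ring fusion has to be cis whether oxypalladation is anti or syn. The step needs chemoselectivity between the hydroxyls (the C1′ hydroxyl could close only to an oxetane or in a 5-endo mode, and the primary oxygen is blocked as its silyl ether so that no 6-exo tetrahydropyran can form) and regioselective hydride loss toward C6 and not toward the ether carbon C7a, which the acidity of the α-hydrogens and the gain of conjugation should secure.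

Step 8
Reactants: 10 (R)-lactic acid [(2R)-2-hydroxypropanoic acid]
Product: 11 (2R)-2-(benzoyloxy)propanoic acid
Conditions: BzCl, pyridine, CH2Cl2, 0 °C → rt; dilute aqueous acid work-up
Reagents that add atoms: benzoyl chloride, O=C(Cl)c1ccccc1
Why: O-Acylation of the α-hydroxy acid with benzoyl chloride (any mixed anhydride is hydrolysed on work-up) installs the benzoate that the target carries at C4′ without touching the stereocenter.

Step 9
Reactants: 11 (2R)-2-(benzoyloxy)propanoic acid
Product: 12 (2R)-2-(benzoyloxy)propanoyl chloride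
Conditions: (COCl)2, DMF (cat.), CH2Cl2, 0 °C → rt
Reagents that add atoms: oxalyl chloride, O=C(Cl)C(=O)Cl
Why: Oxalyl chloride with catalytic DMF (Vilsmeier-type activation) converts the acid into the acid chloride under conditions mild enough to keep the α-acyloxy stereocenter intact.

Step 10
Reactants: 12 (2R)-2-(benzoyloxy)propanoyl chloride
Product: 14 (2R)-3-oxo-4-(triphenyl-λ5-phosphanylidene)butan-2-yl benzoate, via acylmethylphosphonium chloride 13 (not isolated)
Conditions: Ph3PCH3Br (2.0 equiv), n-BuLi (2.0 equiv), THF, 0 °C; then 12, −78 °C → rt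
Reagents that add atoms: methyltriphenylphosphonium bromide, C[P+](c1ccccc1)(c1ccccc1)c1ccccc1.[Br-]
Why: C-Acylation of methylenetriphenylphosphorane by the acid chloride gives phosphonium salt 13, which a second equivalent of the ylide deprotonates to the stabilized keto ylide (ylide acylation with transylidation), the acid chloride reacting at −78 °C much faster than the benzoate or the α-hydrogen.

Step 11
Reactants: 9 (2S,3R,3aR,7aR)-2-({[tert-butyl(diphenyl)silyl]oxy}methyl)-3-hydroxy-2,3,3a,7a-tetrahydro-5H-furo[3,2-b]pyran-5-one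
Product: 15 (2S,3R,3aR,7aR)-3-hydroxy-2-(hydroxymethyl)-2,3,3a,7a-tetrahydro-5H-furo[3,2-b]pyran-5-one
Conditions: HF·pyridine, THF/pyridine, 0 °C → rt
Reagents that add atoms: none
Why: Fluoride-mediated Si–O cleavage with buffered HF·pyridine removes the silyl helper under non-basic conditions, which avoids γ-deprotonation and ring opening of the γ-alkoxy unsaturated lactone.

Step 12
Reactants: 15 (2S,3R,3aR,7aR)-3-hydroxy-2-(hydroxymethyl)-2,3,3a,7a-tetrahydro-5H-furo[3,2-b]pyran-5-one
Product: 16 (2R,3S,3aR,7aR)-3-hydroxy-5-oxo-2,3,3a,7a-tetrahydro-5H-furo[3,2-b]pyran-2-carbaldehyde (same spatial arrangement as 15; descriptors change by priority only)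
Conditions: TEMPO (2,2,6,6-tetramethylpiperidin-1-oxyl, cat.), PhI(OAc)2, CH2Cl2, rt
Reagents that add atoms: none
Why: The oxoammonium-mediated oxidation is selective for the primary alcohol over the hindered secondary C3 hydroxyl and stops at the aldehyde, and its near-neutral medium should leave the epimerizable C2 center untouched.

Step 13
Reactants: 16 (2R,3S,3aR,7aR)-3-hydroxy-5-oxo-2,3,3a,7a-tetrahydro-5H-furo[3,2-b]pyran-2-carbaldehyde; 14 (2R)-3-oxo-4-(triphenyl-λ5-phosphanylidene)butan-2-yl benzoate
Product: 17 (2R,4E)-5-[(2S,3R,3aR,7aR)-3-hydroxy-5-oxo-2,3,3a,7a-tetrahydro-5H-furo[3,2-b]pyran-2-yl]-3-oxopent-4-en-2-yl benzoate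
Conditions: CH2Cl2, rt (toluene, 50 °C if slow)
Reagents that add atoms: none
Why: Wittig olefination with the stabilized acyl ylide needs no added base, so C2 should not epimerize, and the reversible addition typical of stabilized ylides gives the E enone.

Step 14
Reactants: 17 (2R,4E)-5-[(2S,3R,3aR,7aR)-3-hydroxy-5-oxo-2,3,3a,7a-tetrahydro-5H-furo[3,2-b]pyran-2-yl]-3-oxopent-4-en-2-yl benzoate
Product: 18 (2R,3S,4E)-3-hydroxy-5-[(2S,3R,3aR,7aR)-3-hydroxy-5-oxo-2,3,3a,7a-tetrahydro-5H-furo[3,2-b]pyran-2-yl]pent-4-en-2-yl benzoate (CNP0143030.1)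
Conditions: (S)-2-methyl-CBS-oxazaborolidine [(3aS)-1-methyl-3,3-diphenylhexahydropyrrolo[1,2-c][1,3,2]oxazaborole] (0.5–1 equiv), catecholborane (excess), toluene/CH2Cl2, −78 °C; then H2O
Reagents that add atoms: none
Why: Corey–Bakshi–Shibata reduction delivers hydride 1,2 to the enone carbonyl with the alkenyl group acting as the large substituent, so the (S)-oxazaborolidine should give the (3′S) carbinol (anti to the C4′ benzoate) under catalyst control, while cold catecholborane leaves the benzoate and the s-trans-locked unsaturated lactone untouched and its excess covers the free C3 hydroxyl.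

**Compound list**

1 | (4S,5S)-2,2-dimethyl-1,3-dioxolane-4,5-dimethanol (2,3-O-isopropylidene-L-threitol) | OC[C@@H]1OC(C)(C)O[C@H]1CO | starting material
2 | [(4S,5S)-5-({[tert-butyl(diphenyl)silyl]oxy}methyl)-2,2-dimethyl-1,3-dioxolan-4-yl]methanol | OC[C@@H]1OC(C)(C)O[C@H]1CO[Si](c2ccccc2)(c3ccccc3)C(C)(C)C | intermediate
3 | (4R,5S)-5-({[tert-butyl(diphenyl)silyl]oxy}methyl)-2,2-dimethyl-1,3-dioxolane-4-carbaldehyde | O=C[C@@H]1OC(C)(C)O[C@H]1CO[Si](c2ccccc2)(c3ccccc3)C(C)(C)C | intermediate
4 | (1S)-1-[(4S,5S)-5-({[tert-butyl(diphenyl)silyl]oxy}methyl)-2,2-dimethyl-1,3-dioxolan-4-yl]prop-2-en-1-ol | C=C[C@H](O)[C@@H]1OC(C)(C)O[C@H]1CO[Si](c2ccccc2)(c3ccccc3)C(C)(C)C | intermediate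
5 | (1S)-1-[(4S,5S)-5-({[tert-butyl(diphenyl)silyl]oxy}methyl)-2,2-dimethyl-1,3-dioxolan-4-yl]prop-2-en-1-yl but-3-enoate | C=CCC(=O)O[C@@H](C=C)[C@@H]1OC(C)(C)O[C@H]1CO[Si](c2ccccc2)(c3ccccc3)C(C)(C)C | intermediate
6 | (6S)-6-[(4S,5S)-5-({[tert-butyl(diphenyl)silyl]oxy}methyl)-2,2-dimethyl-1,3-dioxolan-4-yl]-3,6-dihydro-2H-pyran-2-one | O=C1CC=C[C@H](O1)[C@@H]2OC(C)(C)O[C@H]2CO[Si](c3ccccc3)(c4ccccc4)C(C)(C)C | intermediate
7 | (6S)-6-[(1R,2S)-3-{[tert-butyl(diphenyl)silyl]oxy}-1,2-dihydroxypropyl]-3,6-dihydro-2H-pyran-2-one | O=C1CC=C[C@H](O1)[C@H](O)[C@@H](O)CO[Si](c2ccccc2)(c3ccccc3)C(C)(C)C | intermediate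
8 | C7-chloropalladium adduct: the C6H2–C7H(PdCl) hexahydro analogue of 9, PdCl on C7 trans to the C7a–O1 bond, C2, C3, C3a and C7a arranged as in 9 | CC(C)(C)[Si](c3ccccc3)(c4ccccc4)OC[C@@H]1O[C@@H]2[C@@H]([Pd]Cl)CC(=O)O[C@@H]2[C@@H]1O | intermediate
9 | (2S,3R,3aR,7aR)-2-({[tert-butyl(diphenyl)silyl]oxy}methyl)-3-hydroxy-2,3,3a,7a-tetrahydro-5H-furo[3,2-b]pyran-5-one | CC(C)(C)[Si](c3ccccc3)(c4ccccc4)OC[C@@H]1O[C@@H]2C=CC(=O)O[C@@H]2[C@@H]1O | intermediate
10 | (R)-lactic acid [(2R)-2-hydroxypropanoic acid] | C[C@@H](O)C(O)=O | starting material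
11 | (2R)-2-(benzoyloxy)propanoic acid | C[C@@H](OC(=O)c1ccccc1)C(O)=O | intermediate
12 | (2R)-2-(benzoyloxy)propanoyl chloride | C[C@@H](OC(=O)c1ccccc1)C(Cl)=O | intermediate
13 | [(3R)-3-(benzoyloxy)-2-oxobutyl](triphenyl)phosphonium chloride | C[C@@H](OC(=O)c1ccccc1)C(=O)C[P+](c1ccccc1)(c1ccccc1)c1ccccc1.[Cl-] | intermediate
14 | (2R)-3-oxo-4-(triphenyl-λ5-phosphanylidene)butan-2-yl benzoate | C[C@@H](OC(=O)c1ccccc1)C(=O)C=P(c1ccccc1)(c1ccccc1)c1ccccc1 | intermediate
15 | (2S,3R,3aR,7aR)-3-hydroxy-2-(hydroxymethyl)-2,3,3a,7a-tetrahydro-5H-furo[3,2-b]pyran-5-one | OC[C@@H]1O[C@@H]2C=CC(=O)O[C@@H]2[C@@H]1O | intermediate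
16 | (2R,3S,3aR,7aR)-3-hydroxy-5-oxo-2,3,3a,7a-tetrahydro-5H-furo[3,2-b]pyran-2-carbaldehyde | O=C[C@@H]1O[C@@H]2C=CC(=O)O[C@@H]2[C@@H]1O | intermediate
17 | (2R,4E)-5-[(2S,3R,3aR,7aR)-3-hydroxy-5-oxo-2,3,3a,7a-tetrahydro-5H-furo[3,2-b]pyran-2-yl]-3-oxopent-4-en-2-yl benzoate | C[C@@H](OC(=O)c3ccccc3)C(=O)/C=C/[C@@H]1O[C@@H]2C=CC(=O)O[C@@H]2[C@@H]1O | intermediate
18 | (2R,3S,4E)-3-hydroxy-5-[(2S,3R,3aR,7aR)-3-hydroxy-5-oxo-2,3,3a,7a-tetrahydro-5H-furo[3,2-b]pyran-2-yl]pent-4-en-2-yl benzoate | C[C@@H](OC(=O)c1ccccc1)[C@@H](O)/C=C/[C@@H]1O[C@@H]2C=CC(=O)O[C@@H]2[C@@H]1O | target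

**Step count and risks**

Total: 14 steps. Longest linear sequence: 11 steps (steps 1–7 and 11–14); the ylide branch (steps 8–10) adds 3.

Step 7 (key step). What may go wrong: HPdCl released in the cycle, or adventitious acid, moves the ring alkene of 7 into conjugation before oxypalladation, after which the hydroxyl would add in a conjugate sense and give a bridged ether; or oxypalladation of the ring alkene next to the crowded all-cis array is too slow. The fallback sets out from 7 and comes back at 9, using electrophilic selenium in place of palladium. PhSeCl (CH2Cl2, −78 °C) should form the seleniranium ion on the alkene face away from the side chain, and the C2′ hydroxyl opens it 5-exo at the future C7a to give the 7-(phenylselanyl) hexahydro lactone F1. Oxidation (H2O2, pyridine, CH2Cl2, 0 °C) and syn selenoxide elimination, which runs away from the ether-bearing carbon toward C6, should then give 9.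

Step 14. What may go wrong: insufficient facial control, because the catalyst has to override the Felkin–Anh preference of the α-benzoyloxy ketone, or competing conjugate reduction of the enone. The fallback sets out from 17 and comes back at 18, using substrate control followed by inversion. Luche reduction (NaBH4, CeCl3·7H2O, MeOH, −78 °C) should follow the polar Felkin–Anh preference and give mainly the (3′R) epimer of the target F2. Mitsunobu inversion of its allylic hydroxyl with chloroacetic acid (PPh3, DIAD, THF, 0 °C; the C3 hydroxyl on the concave face of the bicycle is expected to react much more slowly) gives the (3′S) chloroacetate F3. Thiourea (NaHCO3, EtOH, rt) then removes the chloroacetyl group in the presence of the benzoate and the lactone to give 18.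

Step 3. What may go wrong: poor facial selectivity in the vinyl addition, or partial epimerization of the α-alkoxy aldehyde. The fallback sets out from 3 and comes back at 5, and makes both epimers converge instead of relying on selectivity. Plain CH2=CHMgBr (THF, −78 °C) gives 4 together with its (1R) epimer F4, and the two are separated. Alcohol 4 is esterified as in step 4, while F4 is esterified with but-3-enoic acid under Mitsunobu conditions (PPh3, DIAD, THF, 0 °C), the SN2 inversion at the carbinol carbon turning it into the same ester 5.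

**Further compounds**

F1 | step 7 | 7-(phenylselanyl) hexahydro analogue of 9 (C6H2–C7H(SePh); SePh trans to the C7a–O1 bond; C2, C3, C3a and C7a arranged as in 9) | CC(C)(C)[Si](c3ccccc3)(c4ccccc4)OC[C@@H]1O[C@@H]2[C@@H]([Se]c5ccccc5)CC(=O)O[C@@H]2[C@@H]1O
F2 | step 14 | (2R,3R,4E)-3-hydroxy-5-[(2S,3R,3aR,7aR)-3-hydroxy-5-oxo-2,3,3a,7a-tetrahydro-5H-furo[3,2-b]pyran-2-yl]pent-4-en-2-yl benzoate | C[C@@H](OC(=O)c3ccccc3)[C@H](O)/C=C/[C@@H]1O[C@@H]2C=CC(=O)O[C@@H]2[C@@H]1O
F3 | step 14 | (2R,3S,4E)-3-[(chloroacetyl)oxy]-5-[(2S,3R,3aR,7aR)-3-hydroxy-5-oxo-2,3,3a,7a-tetrahydro-5H-furo[3,2-b]pyran-2-yl]pent-4-en-2-yl benzoate | C[C@@H](OC(=O)c3ccccc3)[C@@H](OC(=O)CCl)/C=C/[C@@H]1O[C@@H]2C=CC(=O)O[C@@H]2[C@@H]1O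
F4 | step 3 | (1R)-1-[(4S,5S)-5-({[tert-butyl(diphenyl)silyl]oxy}methyl)-2,2-dimethyl-1,3-dioxolan-4-yl]prop-2-en-1-ol | C=C[C@@H](O)[C@@H]1OC(C)(C)O[C@H]1CO[Si](c2ccccc2)(c3ccccc3)C(C)(C)C
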